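## Retrosynthetic overview
1. The target comes from global desilylation and oxidation of the C8 carbinol. The eleven-membered carbocycle is the last ring formed, closed at C8–C9 by CrCl2/NiCl2 coupling of a (Z)-2-iodoallyl ether with the C8 aldehyde.
2. The oxirane is the first ring formed. It is made on the open chain by C7–OH-directed VO(acac)2 epoxidation of the E-C5=C6 alkene, and the C4 senecioate comes from acylation.
3. Key bond C5–C6: an intermolecular lithium aldol of an ethyl ynone (C1–C5) with (R)-glyceraldehyde acetonide (C6–C8), followed by dehydration. C4 is set by CBS reduction and Z-C2=C3 by Lindlar semihydrogenation.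
4. C10, C9 and C12 are added to C11 by methylenation, hydroboration, oxidation and an iodo-Wittig olefination.
5. The quaternary C1 comes from geraniol by Sharpless epoxidation and an organoaluminium-promoted 1,2-shift of the siloxymethyl group.

Assumption: the SMILES is read literally, so both ring alkenes are Z and the oxirane is trans. Ring numbering: C1 quaternary, C2=C3, C4 ester, C5/C6 oxirane, C7 OH, C8 C=O, C9(C12H2OH)=C10, C11H2. This gives 1S,4R,5S,6S,7S.

## Route

Step 1
Reactants: 1 geraniol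
Product: 2 (2S,3S)-2,3-epoxygeraniol
Conditions: Ti(OiPr)4 (5 mol%), L-(+)-diethyl tartrate (7 mol%), t-BuOOH (decane), 4 Å MS, CH2Cl2, −20 °C
Reagents that add atoms: tert-butyl hydroperoxide CC(C)(C)OO
Why: Katsuki–Sharpless asymmetric epoxidation touches only the allylic alkene, and L-(+)-tartrate gives the (2S,3S)-oxirane (about 95% ee), which is the source of the C1 configuration.

Step 2
Reactants: 2 (2S,3S)-2,3-epoxygeraniol
Product: 3 (2S,3S)-2,3-epoxygeranyl tert-butyldimethylsilyl ether
Conditions: TBSCl, imidazole, DMF, 0 °C → rt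
Reagents that add atoms: tert-butyldimethylsilyl chloride CC(C)(C)[Si](C)(C)Cl
Why: Routine silyl ether formation that creates no stereocentre and supplies the bulky siloxymethyl group needed for the shift in step 3.

Step 3
Reactants: 3 (2S,3S)-2,3-epoxygeranyl tert-butyldimethylsilyl ether
Product: 4 (S)-2-[(tert-butyldimethylsilyloxy)methyl]-2,6-dimethylhept-5-enal
Conditions: MeAl(OAr)2 (Ar = 4-bromo-2,6-di-tert-butylphenyl, 2 equiv, from Me3Al + 2 ArOH, CH2Cl2, rt), then 3, −78 → −40 °C; dil. HCl
Reagents that add atoms: none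
Why: In this organoaluminium-promoted epoxide-to-aldehyde (semipinacol-type) rearrangement the oxirane opens at its tertiary carbon and the siloxymethyl group migrates anti to the leaving oxygen, so quaternary C1 forms by inversion with full chirality transfer.

Step 4
Reactants: 4 (S)-2-[(tert-butyldimethylsilyloxy)methyl]-2,6-dimethylhept-5-enal
Product: 5 (R)-3-[(tert-butyldimethylsilyloxy)methyl]-3,7-dimethyloct-6-en-1-yne
Conditions: dimethyl (1-diazo-2-oxopropyl)phosphonate, K2CO3, MeOH, 0 °C → rt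
Reagents that add atoms: dimethyl (1-diazo-2-oxopropyl)phosphonate COP(=O)(OC)C(=[N+]=[N-])C(C)=O
Why: Seyferth–Gilbert homologation (Ohira–Bestmann variant) converts the non-enolisable aldehyde into the C2≡C3 alkyne under mild base, leaving C1 and the silyl ether untouched.

Step 5
Reactants: 5 (R)-3-[(tert-butyldimethylsilyloxy)methyl]-3,7-dimethyloct-6-en-1-yne; 6 N-methoxy-N-methylpropanamide
Product: 8 (R)-6-[(tert-butyldimethylsilyloxy)methyl]-6,10-dimethylundec-9-en-4-yn-3-one, via lithium acetylide 7 (not isolated)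
Conditions: n-BuLi, THF, −78 °C; then 6, −78 → 0 °C; aq. NH4Cl
Reagents that add atoms: none
Why: In this Weinreb ketone synthesis the chelated tetrahedral adduct survives until work-up, so the acetylide adds only once and gives the ethyl ynone.

Step 6
Reactants: 9 1,2:5,6-di-O-isopropylidene-D-mannitol
Product: 10 (R)-2,3-O-isopropylideneglyceraldehyde
Conditions: NaIO4, CH2Cl2/sat. aq. NaHCO3, rt; used fresh
Reagents that add atoms: none
Why: Malaprade glycol cleavage of the central diol gives two equivalents of the aldehyde, whose stereocentre (future C7) comes unchanged from D-mannitol.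

Step 7
Reactants: 8 (R)-6-[(tert-butyldimethylsilyloxy)methyl]-6,10-dimethylundec-9-en-4-yn-3-one; 10 (R)-2,3-O-isopropylideneglyceraldehyde
Product: 12 β-hydroxy ynone (aldol adduct; mixture at C5 and C6), via lithium enolate 11 (not isolated)
Conditions: LiN(iPr)2, THF, −78 °C; then 10, −78 °C; aq. NH4Cl
Reagents that add atoms: none
Why: This intermolecular lithium aldol addition forms C5–C6 and joins the C1–C5 and C6–C8 fragments; 8 has one enolisable site and a shielded alkyne terminus, and the two new centres are erased in step 8.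

Step 8
Reactants: 12 β-hydroxy ynone
Product: 14 (E)-enynone (C4 ketone; E-C5=C6), via C6 mesylate 13 (not isolated)
Conditions: MsCl, Et3N, CH2Cl2, −10 °C; then DBU, 0 °C → rt
Reagents that add atoms: none
Why: Mesylation and E1cB elimination complete the aldol condensation and give the E-enone, with the C4 carbonyl trans to C7, because that geometry avoids allylic strain in the eliminating enolate.

Step 9
Reactants: 14 (E)-enynone
Product: 15 enynol with the C4 carbinol set (4S by CIP here; spatially as in the target)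
Conditions: (S)-2-methyl-CBS-oxazaborolidine (0.3 equiv), catecholborane (2 equiv), toluene, −78 °C
Reagents that add atoms: none
Why: In this Corey–Bakshi–Shibata reduction the rod-shaped alkynyl arm is the small group and the α-branched alkenyl arm the large one, so the (S)-catalyst sets C4 as in the target, and catecholborane leaves the alkenes alone at −78 °C.

Step 10
Reactants: 15 enynol
Product: 16 (2Z,5E)-dienol (4R)
Conditions: H2 (1 atm), 5% Pd/CaCO3 poisoned with Pb(OAc)2, quinoline, EtOAc, rt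
Reagents that add atoms: none
Why: Lindlar semihydrogenation adds H2 syn to the only alkyne and stops at Z-C2=C3, while the two trisubstituted alkenes are inert.

Step 11
Reactants: 16 (2Z,5E)-dienol
Product: 17 C4 pivalate
Conditions: PivCl, pyridine, DMAP (cat.), CH2Cl2, 0 °C → rt
Reagents that add atoms: pivaloyl chloride CC(C)(C)C(=O)Cl
Why: This ester protection masks C4–OH through the ylide, borane and oxidation steps, and the pivalate falls off without an extra step under the hydride of step 18.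

Step 12
Reactants: 17 C4 pivalate
Product: 18 C11 primary alcohol
Conditions: Bu4NF, THF, rt; aq. NH4Cl
Reagents that add atoms: none
Why: Fluoride-induced desilylation frees the neopentyl alcohol without affecting the pivalate or the acetonide.

Step 13
Reactants: 18 C11 primary alcohol
Product: 19 C11 aldehyde
Conditions: Dess–Martin periodinane, CH2Cl2, 0 °C → rt
Reagents that add atoms: none
Why: Dess–Martin oxidation gives the non-enolisable aldehyde under near-neutral conditions, so nothing can epimerise or migrate.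

Step 14
Reactants: 19 C11 aldehyde
Product: 20 C1 vinyl compound (C11=C10H2)
Conditions: Ph3PCH3Br, KN(SiMe3)2, THF, 0 °C; then 19, −78 → 0 °C
Reagents that add atoms: methyltriphenylphosphonium bromide C[P+](c1ccccc1)(c1ccccc1)c1ccccc1.[Br-]
Why: Wittig methylenation adds C10, and the aldehyde reacts with the ylide far faster than the hindered pivalate does.

Step 15
Reactants: 20 C1 vinyl compound
Product: 22 C10 primary alcohol, via B-alkyl-9-BBN adduct 21 (not isolated)
Conditions: 9-BBN (1.3 equiv), THF, 0 °C → rt; then NaOH, H2O2, 0 °C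
Reagents that add atoms: hydrogen peroxide OO
Why: In this Brown hydroboration–oxidation 9-BBN attacks only the monosubstituted alkene, anti-Markovnikov, and ignores the hindered Z-disubstituted and trisubstituted alkenes.

Step 16
Reactants: 22 C10 primary alcohol
Product: 23 C10 aldehyde
Conditions: Dess–Martin periodinane, CH2Cl2, 0 °C → rt
Reagents that add atoms: none
Why: Dess–Martin oxidation stops cleanly at the aldehyde and tolerates the ester, the acetonide and all the alkenes.

Step 17
Reactants: 23 C10 aldehyde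
Product: 24 ethyl (Z)-2-iodoenoate (C12 ester; iodine on C9 cis to C11)
Conditions: Ph3P=CHCO2Et, N-iodosuccinimide, CH2Cl2, −20 °C; then 23, −20 °C → rt
Reagents that add atoms: ethyl (triphenylphosphoranylidene)acetate CCOC(=O)C=P(c1ccccc1)(c1ccccc1)c1ccccc1; N-iodosuccinimide O=C1CCC(=O)N1I
Why: Wittig olefination with the stabilised iodo-ylide places the ester trans to the C11 chain, which is the (Z)-iodoenoate geometry needed for C9=C10, and the minor E isomer is removed by chromatography.

Step 18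
Reactants: 24 ethyl (Z)-2-iodoenoate
Product: 25 C4,C12-diol
Conditions: i-Bu2AlH (6 equiv), CH2Cl2, −78 → −20 °C; aq. potassium sodium tartrate
Reagents that add atoms: none
Why: In this hydride reduction i-Bu2AlH reduces the enoate 1,2 to the C12 allylic alcohol and cleaves the pivalate in the same pot, while the alkenyl iodide is inert.

Step 19
Reactants: 25 C4,C12-diol
Product: 26 C12 tert-butyldiphenylsilyl ether (C4–OH free)
Conditions: TBDPSCl (1.05 equiv), imidazole, CH2Cl2, 0 °C
Reagents that add atoms: tert-butyldiphenylsilyl chloride CC(C)(C)[Si](Cl)(c1ccccc1)c1ccccc1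
Why: This silylation is chemoselective because the bulky chloride reacts only with the primary allylic alcohol and not with the hindered secondary one.

Step 20
Reactants: 26 C12 tert-butyldiphenylsilyl ether; 27 senecioic acid (3-methylbut-2-enoic acid)
Product: 28 C4 senecioate
Conditions: DCC, DMAP (cat.), CH2Cl2, 0 °C → rt
Reagents that add atoms: none
Why: Steglich esterification acylates C4–OH with retention, and the carbodiimide route avoids the vinylketene pathway that deconjugates senecioyl chloride.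

Step 21
Reactants: 28 C4 senecioate
Product: 29 C7,C8-diol
Conditions: AcOH/H2O (4:1), 35 °C
Reagents that add atoms: none
Why: This acid-catalysed acetal hydrolysis of the terminal acetonide is mild enough for the tert-butyldiphenylsilyl ether, the ester and the alkenyl iodide.

Step 22
Reactants: 29 C7,C8-diol
Product: 30 C8 triethylsilyl ether (C7–OH free)
Conditions: TESCl (1.05 equiv), imidazole, CH2Cl2, −20 °C
Reagents that add atoms: triethylsilyl chloride CC[Si](Cl)(CC)CC
Why: Selective silylation of the primary alcohol leaves the allylic C7–OH free as the directing group for step 23.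

Step 23
Reactants: 30 C8 triethylsilyl ether
Product: 31 (5S,6S)-epoxy alcohol
Conditions: VO(acac)2 (5 mol%), t-BuOOH (decane), CH2Cl2, 0 °C → rt
Reagents that add atoms: tert-butyl hydroperoxide CC(C)(C)OO
Why: Hydroxyl-directed vanadium epoxidation reaches only the alkene allylic to C7–OH, and A(1,3) strain between the C5 methyl (cis to C7) and the C8 arm enforces the threo (syn) transition state, which sets C5 and C6.

Step 24
Reactants: 31 (5S,6S)-epoxy alcohol
Product: 32 C7 tert-butyldimethylsilyl ether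
Conditions: TBSOTf, 2,6-lutidine, CH2Cl2, −78 °C
Reagents that add atoms: tert-butyldimethylsilyl triflate CC(C)(C)[Si](C)(C)OS(=O)(=O)C(F)(F)F
Why: Low-temperature silylation with a buffered triflate protects the hindered C7–OH, blocks Payne migration and does not open the oxirane.

Step 25
Reactants: 32 C7 tert-butyldimethylsilyl ether
Product: 33 C8 primary alcohol
Conditions: HF·pyridine, pyridine, THF, 0 °C
Reagents that add atoms: none
Why: This desilylation is selective because the primary triethylsilyl ether is cleaved much faster than the secondary tert-butyldimethylsilyl and the tert-butyldiphenylsilyl ethers.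

Step 26
Reactants: 33 C8 primary alcohol
Product: 34 C8 aldehyde
Conditions: Dess–Martin periodinane, CH2Cl2, 0 °C → rt
Reagents that add atoms: none
Why: Dess–Martin oxidation gives the α-silyloxy aldehyde without base, so C7 does not epimerise and the oxirane is not eliminated.

Step 27
Reactants: 34 C8 aldehyde
Product: 35 eleven-membered allylic alcohol (C8 epimers)
Conditions: CrCl2 (15 equiv), NiCl2 (0.15 equiv), DMSO/THF (3:1), 0.002 M, slow addition, rt
Reagents that add atoms: none
Why: Nozaki–Hiyama–Kishi macrocyclisation adds the alkenylchromium species only to the aldehyde, tolerates the ester, oxirane and silyl ethers and carries the iodide geometry into C9=C10, and the new C8 centre is irrelevant because step 28 removes it.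

Step 28
Reactants: 35 eleven-membered allylic alcohol
Product: 36 bis-silylated macrocyclic enone
Conditions: Dess–Martin periodinane, CH2Cl2, 0 °C → rt
Reagents that add atoms: none
Why: Dess–Martin oxidation of the only free (allylic) alcohol converges both C8 epimers on the enone under base-free conditions.

Step 29
Reactants: 36 bis-silylated macrocyclic enone
Product: 37 target CNP0163063.1
Conditions: HF·pyridine (excess), THF, 0 °C → rt, polypropylene vessel
Reagents that add atoms: none
Why: Fluoride desilylation under mildly acidic conditions frees C7–OH and C12–OH and avoids the base-induced enolisation at C7 that would open the oxirane.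

## Compound list
1 | geraniol | CC(C)=CCC/C(C)=C/CO | starting material
2 | (2S,3S)-2,3-epoxygeraniol | CC(C)=CCC[C@]1(C)O[C@H]1CO | intermediate
3 | (2S,3S)-2,3-epoxygeranyl TBS ether | CC(C)=CCC[C@]1(C)O[C@H]1CO[Si](C)(C)C(C)(C)C | intermediate
4 | (S)-2-[(TBSO)methyl]-2,6-dimethylhept-5-enal | CC(C)=CCC[C@](C)(C=O)CO[Si](C)(C)C(C)(C)C | intermediate
5 | (R)-3-[(TBSO)methyl]-3,7-dimethyloct-6-en-1-yne | CC(C)=CCC[C@](C)(C#C)CO[Si](C)(C)C(C)(C)C | intermediate
6 | N-methoxy-N-methylpropanamide | CCC(=O)N(C)OC | starting material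
7 | lithium acetylide of 5 (not isolated) | CC(C)=CCC[C@](C)(C#C[Li])CO[Si](C)(C)C(C)(C)C | intermediate
8 | (R)-6-[(TBSO)methyl]-6,10-dimethylundec-9-en-4-yn-3-one | CC(C)=CCC[C@](C)(C#CC(=O)CC)CO[Si](C)(C)C(C)(C)C | intermediate
9 | 1,2:5,6-di-O-isopropylidene-D-mannitol | CC1(C)OC[C@@H](O1)[C@@H](O)[C@H](O)[C@H]1COC(C)(C)O1 | starting material
10 | (R)-2,3-O-isopropylideneglyceraldehyde | O=C[C@H]1COC(C)(C)O1 | intermediate
11 | lithium enolate of 8 (not isolated) | CC(C)=CCC[C@](C)(C#CC(O[Li])=CC)CO[Si](C)(C)C(C)(C)C | intermediate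
12 | β-hydroxy ynone, mixture at C5/C6 | CC(C)=CCC[C@](C)(C#CC(=O)C(C)C(O)[C@H]1COC(C)(C)O1)CO[Si](C)(C)C(C)(C)C | intermediate
13 | C6 mesylate of 12 (not isolated) | CC(C)=CCC[C@](C)(C#CC(=O)C(C)C(OS(C)(=O)=O)[C@H]1COC(C)(C)O1)CO[Si](C)(C)C(C)(C)C | intermediate
14 | (E)-enynone | CC(C)=CCC[C@](C)(C#CC(=O)/C(C)=C/[C@H]1COC(C)(C)O1)CO[Si](C)(C)C(C)(C)C | intermediate
15 | enynol, C4 set | CC(C)=CCC[C@](C)(C#C[C@@H](O)/C(C)=C/[C@H]1COC(C)(C)O1)CO[Si](C)(C)C(C)(C)C | intermediate
16 | (2Z,5E)-dienol, 4R | CC(C)=CCC[C@](C)(/C=C\[C@@H](O)/C(C)=C/[C@H]1COC(C)(C)O1)CO[Si](C)(C)C(C)(C)C | intermediate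
17 | C4 pivalate | CC(C)=CCC[C@](C)(/C=C\[C@@H](OC(=O)C(C)(C)C)/C(C)=C/[C@H]1COC(C)(C)O1)CO[Si](C)(C)C(C)(C)C | intermediate
18 | C11 primary alcohol | CC(C)=CCC[C@](C)(/C=C\[C@@H](OC(=O)C(C)(C)C)/C(C)=C/[C@H]1COC(C)(C)O1)CO | intermediate
19 | C11 aldehyde | CC(C)=CCC[C@](C)(/C=C\[C@@H](OC(=O)C(C)(C)C)/C(C)=C/[C@H]1COC(C)(C)O1)C=O | intermediate
20 | C1 vinyl compound | CC(C)=CCC[C@](C)(/C=C\[C@@H](OC(=O)C(C)(C)C)/C(C)=C/[C@H]1COC(C)(C)O1)C=C | intermediate
21 | B-alkyl-9-BBN adduct (not isolated) | CC(C)=CCC[C@](C)(/C=C\[C@@H](OC(=O)C(C)(C)C)/C(C)=C/[C@H]1COC(C)(C)O1)CCB1C2CCCC1CCC2 | intermediate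
22 | C10 primary alcohol | CC(C)=CCC[C@](C)(/C=C\[C@@H](OC(=O)C(C)(C)C)/C(C)=C/[C@H]1COC(C)(C)O1)CCO | intermediate
23 | C10 aldehyde | CC(C)=CCC[C@](C)(/C=C\[C@@H](OC(=O)C(C)(C)C)/C(C)=C/[C@H]1COC(C)(C)O1)CC=O | intermediate
24 | ethyl (Z)-2-iodoenoate | CC(C)=CCC[C@](C)(/C=C\[C@@H](OC(=O)C(C)(C)C)/C(C)=C/[C@H]1COC(C)(C)O1)C/C=C(\I)C(=O)OCC | intermediate
25 | C4,C12-diol | CC(C)=CCC[C@](C)(/C=C\[C@@H](O)/C(C)=C/[C@H]1COC(C)(C)O1)C/C=C(\I)CO | intermediate
26 | C12 TBDPS ether | CC(C)=CCC[C@](C)(/C=C\[C@@H](O)/C(C)=C/[C@H]1COC(C)(C)O1)C/C=C(\I)CO[Si](c1ccccc1)(c1ccccc1)C(C)(C)C | intermediate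
27 | senecioic acid | CC(C)=CC(=O)O | starting material
28 | C4 senecioate | CC(C)=CCC[C@](C)(/C=C\[C@@H](OC(=O)C=C(C)C)/C(C)=C/[C@H]1COC(C)(C)O1)C/C=C(\I)CO[Si](c1ccccc1)(c1ccccc1)C(C)(C)C | intermediate
29 | C7,C8-diol | CC(C)=CCC[C@](C)(/C=C\[C@@H](OC(=O)C=C(C)C)/C(C)=C/[C@H](O)CO)C/C=C(\I)CO[Si](c1ccccc1)(c1ccccc1)C(C)(C)C | intermediate
30 | C8 TES ether | CC(C)=CCC[C@](C)(/C=C\[C@@H](OC(=O)C=C(C)C)/C(C)=C/[C@H](O)CO[Si](CC)(CC)CC)C/C=C(\I)CO[Si](c1ccccc1)(c1ccccc1)C(C)(C)C | intermediate
31 | (5S,6S)-epoxy alcohol | CC(C)=CCC[C@](C)(/C=C\[C@@H](OC(=O)C=C(C)C)[C@]2(C)O[C@H]2[C@H](O)CO[Si](CC)(CC)CC)C/C=C(\I)CO[Si](c1ccccc1)(c1ccccc1)C(C)(C)C | intermediate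
32 | C7 TBS ether | CC(C)=CCC[C@](C)(/C=C\[C@@H](OC(=O)C=C(C)C)[C@]2(C)O[C@H]2[C@H](O[Si](C)(C)C(C)(C)C)CO[Si](CC)(CC)CC)C/C=C(\I)CO[Si](c1ccccc1)(c1ccccc1)C(C)(C)C | intermediate
33 | C8 primary alcohol | CC(C)=CCC[C@](C)(/C=C\[C@@H](OC(=O)C=C(C)C)[C@]2(C)O[C@H]2[C@H](O[Si](C)(C)C(C)(C)C)CO)C/C=C(\I)CO[Si](c1ccccc1)(c1ccccc1)C(C)(C)C | intermediate
34 | C8 aldehyde | CC(C)=CCC[C@](C)(/C=C\[C@@H](OC(=O)C=C(C)C)[C@]2(C)O[C@H]2[C@H](O[Si](C)(C)C(C)(C)C)C=O)C/C=C(\I)CO[Si](c1ccccc1)(c1ccccc1)C(C)(C)C | intermediate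
35 | eleven-membered allylic alcohol, C8 epimers | CC(C)=CCC[C@]1(C)/C=C\[C@@H](OC(=O)C=C(C)C)[C@]2(C)O[C@H]2[C@H](O[Si](C)(C)C(C)(C)C)C(O)/C(CO[Si](c3ccccc3)(c3ccccc3)C(C)(C)C)=C\C1 | intermediate
36 | bis-silylated macrocyclic enone | CC(C)=CCC[C@]1(C)/C=C\[C@@H](OC(=O)C=C(C)C)[C@]2(C)O[C@H]2[C@H](O[Si](C)(C)C(C)(C)C)C(=O)/C(CO[Si](c3ccccc3)(c3ccccc3)C(C)(C)C)=C\C1 | intermediate
37 | CNP0163063.1 | CC(C)=CCC[C@]1(C)/C=C\[C@@H](OC(=O)C=C(C)C)[C@]2(C)O[C@H]2[C@H](O)C(=O)/C(CO)=C\C1 | target

## Step count and weak points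
Total steps: 29. Longest linear sequence: 28 (steps 1–5 and 7–29, from geraniol).

**Step 27 (ring closure).**
- Risk: closure of the eleven-membered ring competes with oligomerisation and with simple reduction of the iodide. Hindered trisubstituted alkenylchromium species can also lose their geometry.
- Fallback: this sets out from 34 and comes back at 36, replacing carbonyl addition by a stereoretentive acyl cross-coupling. Oxidation with NaClO2, NaH2PO4 and 2-methyl-2-butene gives the carboxylic acid F1. EtSH, DCC and DMAP convert it into the S-ethyl thioester F2. (Me3Sn)2 with Pd(PPh3)4 exchanges iodine for tin with retention to give the alkenylstannane F3. A base-free ketone synthesis with Pd2(dba)3, P(2-furyl)3 and CuOP(O)Ph2 at high dilution then closes the ring directly to enone 36, so 35 and step 28 are not needed.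

**Step 9 (C4).**
- Risk: the remote tert-alkyl group on the alkyne may erode the size difference that the catalyst reads.
- Fallback: this sets out from 14 and comes back at 15, replacing catalyst control by resolution. Reduction with NaBH4 and CeCl3·7H2O in MeOH at −78 °C gives the C4-epimeric enynols F4. A Sharpless kinetic resolution follows (Ti(OiPr)4, L-(+)-diisopropyl tartrate, 0.6 equiv t-BuOOH, −20 °C). It epoxidises only the unwanted C4 epimer to the erythro epoxy alcohol F5, which is separated, and the unreacted alcohol is 15.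

**Step 17 (C9=C10 geometry).**
- Risk: the iodo-ylide may give an unsatisfactory Z/E ratio or react sluggishly.
- Fallback: this sets out from 23 and comes back at 25, building the iodoalkene by trans-hydrometalation of an alkyne instead of by olefination. Dimethyl (1-diazo-2-oxopropyl)phosphonate and K2CO3 in MeOH give the terminal alkyne F6. n-BuLi then paraformaldehyde gives the propargylic alcohol F7. Bu3SnH with [Cp*RuCl]4 adds H and Sn trans, with tin next to the CH2OH group, to give the (Z)-2-stannyl allylic alcohol F8. I2 gives the (Z)-2-iodo allylic alcohol pivalate F9 with retention, and i-Bu2AlH removes the pivalate to give 25.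

## Further compounds
F1 | step 27 | C8 carboxylic acid | CC(C)=CCC[C@](C)(/C=C\[C@@H](OC(=O)C=C(C)C)[C@]2(C)O[C@H]2[C@H](O[Si](C)(C)C(C)(C)C)C(=O)O)C/C=C(\I)CO[Si](c1ccccc1)(c1ccccc1)C(C)(C)C
F2 | step 27 | C8 S-ethyl thioester | CC(C)=CCC[C@](C)(/C=C\[C@@H](OC(=O)C=C(C)C)[C@]2(C)O[C@H]2[C@H](O[Si](C)(C)C(C)(C)C)C(=O)SCC)C/C=C(\I)CO[Si](c1ccccc1)(c1ccccc1)C(C)(C)C
F3 | step 27 | C9 trimethylstannyl thioester | CC(C)=CCC[C@](C)(/C=C\[C@@H](OC(=O)C=C(C)C)[C@]2(C)O[C@H]2[C@H](O[Si](C)(C)C(C)(C)C)C(=O)SCC)C/C=C(\[Sn](C)(C)C)CO[Si](c1ccccc1)(c1ccccc1)C(C)(C)C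
F4 | step 9 | C4-epimeric enynols | CC(C)=CCC[C@](C)(C#CC(O)/C(C)=C/[C@H]1COC(C)(C)O1)CO[Si](C)(C)C(C)(C)C
F5 | step 9 | erythro epoxy alcohol of the unwanted C4 epimer | CC(C)=CCC[C@](C)(C#C[C@H](O)[C@]2(C)O[C@H]2[C@H]1COC(C)(C)O1)CO[Si](C)(C)C(C)(C)C
F6 | step 17 | terminal alkyne (C10≡C9H) | CC(C)=CCC[C@](C)(/C=C\[C@@H](OC(=O)C(C)(C)C)/C(C)=C/[C@H]1COC(C)(C)O1)CC#C
F7 | step 17 | propargylic alcohol | CC(C)=CCC[C@](C)(/C=C\[C@@H](OC(=O)C(C)(C)C)/C(C)=C/[C@H]1COC(C)(C)O1)CC#CCO
F8 | step 17 | (Z)-2-tributylstannyl allylic alcohol | CC(C)=CCC[C@](C)(/C=C\[C@@H](OC(=O)C(C)(C)C)/C(C)=C/[C@H]1COC(C)(C)O1)C/C=C(\[Sn](CCCC)(CCCC)CCCC)CO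
F9 | step 17 | (Z)-2-iodo allylic alcohol pivalate | CC(C)=CCC[C@](C)(/C=C\[C@@H](OC(=O)C(C)(C)C)/C(C)=C/[C@H]1COC(C)(C)O1)C/C=C(\I)CO
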